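**Strategy.** The target is divided into 6-oxopristimerol (from pristimerin) and a seco-guaiane (primed atoms, guaiane numbering) made from (R)-citronellal, 1-bromobut-2-yne and one CH2 of CH2I2. A hetero-Diels–Alder reaction forms the dioxane and leaves C5′ as a silyl aryl ketal. The key step exploits C5′, the allylic, O2-bearing carbon shared by the dioxane, cyclopentene and cycloheptane rings, and the C6′H2–C7′H(isopropenyl) unit, which is a ring-opened gem-dimethylcyclopropane: ionisation at C5′ and attack of the cyclopropane CH2 corner form C5′–C6′, close the seven-membered ring last, fix the cis-propellane and unveil the isopropenyl group by strain release. The precursor carries a 4-(2,2-dimethylcyclopropyl)butan-2-yl chain on C1′.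

Key step: step 14

Assumption: pristimerin (1) is bought and serves as chiral-pool source of the triterpene half, so its ring system is not built de novo.

Numbering: triterpene C1–C30 as in pristimerin (O2 on C2, O3 on C3). Sesquiterpene C1′–C15′ as in guaiane: cyclopentene C1′–C5′ (methyl C15′ on C4′), seven-membered ring C1′, C5′–C10′ (methyl C14′ on C10′, isopropenyl C11′–C13′ on C7′).

Step 1
Reactants: 1 pristimerin
Product: 3 pristimerol 2,3-diacetate, via pristimerol 2 (not isolated)
Conditions: NaBH4, MeOH/THF, 0 °C; then Ac2O, pyridine, DMAP, rt, argon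
Reagents that add atoms: acetic anhydride CC(=O)OC(C)=O
Why: Hydride adds in a 1,6-fashion to the quinone methide at C6 (conjugate reduction) and the air-sensitive catechol is acetylated in the same flask; no stereocenter is formed.

Step 2
Reactants: 3 pristimerol 2,3-diacetate
Product: 4 6-oxopristimerol 2,3-diacetate
Conditions: Rh2(cap)4 (cap = caprolactamate, 1 mol %), t-BuOOH, K2CO3, CH2Cl2, rt
Reagents that add atoms: tert-butyl hydroperoxide CC(C)(C)OO
Why: Allylic oxidation by the tert-butylperoxy radical chain: the C6 methylene is benzylic and allylic at once and is the only allylic CH of the C7=C8 alkene (C9 and C14 are quaternary), so it should be oxidised selectively to the ketone.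

Step 3
Reactants: 4 6-oxopristimerol 2,3-diacetate
Product: 5 6-oxopristimerol
Conditions: K2CO3, MeOH, 0 °C to rt, degassed
Reagents that add atoms: none
Why: Mild methanolysis (transesterification) of the two aryl acetates frees the catechol, while the hindered C29 methyl ester and the non-enolisable C6 ketone are not affected.

Step 4
Reactants: 6 (R)-citronellal
Product: 7 (6R)-8,8-dimethoxy-2,6-dimethyloct-2-ene
Conditions: HC(OMe)3, MeOH, PPTS (cat.), rt
Reagents that add atoms: trimethyl orthoformate COC(OC)OC
Why: Acetalisation under mild acid masks the aldehyde for the oxidative and strongly basic steps that follow and leaves the C3 stereocenter (future C10′) untouched.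

Step 5
Reactants: 7 (6R)-8,8-dimethoxy-2,6-dimethyloct-2-ene
Product: 8 (2E,6R)-8,8-dimethoxy-2,6-dimethyloct-2-en-1-ol
Conditions: SeO2 (cat.), t-BuOOH, CH2Cl2, 0 °C to rt
Reagents that add atoms: tert-butyl hydroperoxide CC(C)(C)OO
Why: Riley oxidation: SeO2 attacks the trisubstituted alkene by an ene reaction and [2,3]-sigmatropic shift at the E-methyl group, giving the E-allylic alcohol needed as directing group, with the hydroperoxide as terminal oxidant.

Step 6
Reactants: 8 (2E,6R)-8,8-dimethoxy-2,6-dimethyloct-2-en-1-ol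
Product: 9 [(1R,2R)-2-[(3R)-5,5-dimethoxy-3-methylpentyl]-1-methylcyclopropyl]methanol
Conditions: Et2Zn, CH2I2, DME, (4S,5S)-2-butyl-N,N,N′,N′-tetramethyl-1,3,2-dioxaborolane-4,5-dicarboxamide (1.2 equiv), CH2Cl2, −10 °C to rt
Reagents that add atoms: diiodomethane ICI
Why: Charette asymmetric Simmons–Smith cyclopropanation: the zinc alkoxide bound to the chiral dioxaborolane delivers CH2 (the future C6′) syn-stereospecifically to one face of the E-allylic alcohol under reagent control, the (4S,5S) ligand being chosen by analogy with the established facial sense for E-allylic alcohols so that ring carbon 2 (future C7′) becomes R.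

Step 7
Reactants: 9 [(1R,2R)-2-[(3R)-5,5-dimethoxy-3-methylpentyl]-1-methylcyclopropyl]methanol
Product: 10 (1R,2R)-2-[(3R)-5,5-dimethoxy-3-methylpentyl]-1-methylcyclopropane-1-carbaldehyde
Conditions: Dess–Martin periodinane, NaHCO3, CH2Cl2, 0 °C to rt
Reagents that add atoms: none
Why: Dess–Martin oxidation of the neopentyl primary alcohol stops at the aldehyde, which has no α-hydrogen and cannot epimerise; the acetal survives the buffered conditions.

Step 8
Reactants: 10 (1R,2R)-2-[(3R)-5,5-dimethoxy-3-methylpentyl]-1-methylcyclopropane-1-carbaldehyde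
Product: 12 (1R)-1-[(3R)-5,5-dimethoxy-3-methylpentyl]-2,2-dimethylcyclopropane, via hydrazone 11 (not isolated)
Conditions: N2H4·H2O, KOH, diethylene glycol, 130 °C then 200 °C
Reagents that add atoms: none
Why: Wolff–Kishner reduction (Huang-Minlon conditions) turns the formyl group into the second methyl through the hydrazone anion and a diimide, without a cyclopropylcarbinyl cation or radical that would open the ring; the acetal is stable to base.

Step 9
Reactants: 12 (1R)-1-[(3R)-5,5-dimethoxy-3-methylpentyl]-2,2-dimethylcyclopropane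
Product: 13 (3R)-5-[(1R)-2,2-dimethylcyclopropyl]-3-methylpentanal
Conditions: AcOH/H2O/THF, rt
Reagents that add atoms: water O
Why: Acid-catalysed acetal hydrolysis frees the aldehyde; the alkyl-substituted cyclopropane is stable to dilute acid at room temperature.

Step 10
Reactants: 13 (3R)-5-[(1R)-2,2-dimethylcyclopropyl]-3-methylpentanal; 14 1-bromobut-2-yne
Product: 17 (3R)-2-(but-2-yn-1-yl)-5-[(1R)-2,2-dimethylcyclopropyl]-3-methylpentanal, via N-tert-butyl imine 15 (not isolated), via alkylated imine 16 (not isolated)
Conditions: t-BuNH2, 4 Å MS, Et2O, rt; LiN(i-Pr)2, THF, −78 to 0 °C; 14, −78 °C to rt; aq. oxalic acid, rt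
Reagents that add atoms: water O
Why: Metalloenamine (Stork) alkylation: the lithiated imine is monoalkylated at the α-carbon by the propargylic bromide in an SN2 reaction and mild acid returns the aldehyde; the new α-stereocenter forms as a mixture and becomes sp2 at step 12.

Step 11
Reactants: 17 (3R)-2-(but-2-yn-1-yl)-5-[(1R)-2,2-dimethylcyclopropyl]-3-methylpentanal
Product: 18 5-[(2R)-4-[(1R)-2,2-dimethylcyclopropyl]butan-2-yl]-2-methylcyclopent-2-en-1-one
Conditions: [Rh(dppe)]2(BF4)2 (10 mol %), acetone, rt to 60 °C
Reagents that add atoms: none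
Why: Rhodium-catalysed intramolecular trans-hydroacylation of the 4-alkynal: the aldehyde C–H bond adds oxidatively and the acyl–rhodium hydride adds across the alkyne in the 5-endo sense to give the 2-methylcyclopent-2-enone; the ring-carbon epimers at C1′ are erased in the next step.

Step 12
Reactants: 18 5-[(2R)-4-[(1R)-2,2-dimethylcyclopropyl]butan-2-yl]-2-methylcyclopent-2-en-1-one
Product: 19 tert-butyl-[[2-[(2R)-4-[(1R)-2,2-dimethylcyclopropyl]butan-2-yl]-5-methylcyclopenta-1,4-dien-1-yl]oxy]dimethylsilane
Conditions: LiN(i-Pr)2, THF, −78 °C; TBSCl, HMPA, −78 to 0 °C; used at once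
Reagents that add atoms: tert-butyldimethylsilyl chloride CC(C)(C)[Si](C)(C)Cl
Why: Kinetic deprotonation of the cyclopentenone at the α′ carbon (C1′) by the hindered amide base and O-silylation of the cross-conjugated dienolate give the 2-silyloxy diene regiospecifically, with C1′ now sp2.

Step 13
Reactants: 5 6-oxopristimerol; 19 tert-butyl-[[2-[(2R)-4-[(1R)-2,2-dimethylcyclopropyl]butan-2-yl]-5-methylcyclopenta-1,4-dien-1-yl]oxy]dimethylsilane
Product: 21 silyl ketal (1′S,5′R; O3–C1′ and O2–C5′ bonded; OTBS on C5′; C3′=C4′ alkene; C1′ carries the cyclopropylbutan-2-yl chain), via o-quinone 20 (not isolated)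
Conditions: 5, Ag2O, Na2SO4, Et2O, rt, filtered under argon; then 19 (1.5 equiv), CH2Cl2, −40 °C to rt
Reagents that add atoms: none
Why: Inverse-electron-demand hetero-Diels–Alder reaction of the o-quinone (heterodiene O3=C3–C2=O2) with the silyl enol ether C1′=C5′: the nucleophilic β-carbon C1′ bonds to O3 (the oxygen whose attack leaves the O2 phenoxide para to the C6 ketone) and O2 closes suprafacially on the oxocarbenium carbon C5′ (cis fusion), while the face is chosen by A(1,3) strain between OTBS and the C10′ stereocenter (C10′–H eclipses the enol ether, so the quinone comes anti to the C9′ chain and syn to the methyl), which should give 1′S.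

Step 14
Reactants: 21 silyl ketal
Product: 22 CNP0317749.1 (target)
Conditions: TMSOTf (1.2 equiv), 2,6-di-tert-butyl-4-methylpyridine (2 equiv), CH2Cl2 (0.002 M), −78 to −20 °C
Reagents that add atoms: none
Why: Proposed new method: TMSOTf silylates the exocyclic silyloxy oxygen of 21 and expels TBSOTMS, giving the C5′ cation, stabilised both by the aryloxy oxygen O2 and as an allyl cation (C5′–C4′–C3′); the tethered gem-dimethylcyclopropane then acts as a σ-nucleophile, its unsubstituted CH2 corner (C6′) bonding to C5′ while the C6′–C11′ bond breaks in the Markovnikov sense to the tertiary C11′ cation, which loses a methyl proton to the hindered pyridine to give the isopropenyl group, with about 27 kcal/mol of ring strain driving the step. The closest known reaction types are the oxocarbenium–alkene Prins cyclization and the Markovnikov-selective electrophilic ring opening of alkylcyclopropanes. The seven-membered ring (C1′, C5′–C10′) is closed by the C5′–C6′ bond through attack of the distal cyclopropane carbon (the bond that breaks lies outside the new ring); the alternative attack at the proximal corner C7′, which would give a six-membered ring, is disfavoured by the contact between two fully substituted carbons and by the preference of electrophiles for the least substituted corner. The new quaternary stereocenter C5′ is fixed by the tether from C1′, which reaches only the face cis to C10′, so the dioxane, cyclopentene and cycloheptane rings come out as the cis-propellane; C7′ keeps its configuration because neither of its bonds to C6′ or C11′ is broken. Site selectivity on the allyl cation (C5′ against C3′) is secured by ring size (seven-membered against a bridged nine-membered ring), and proton loss from a methyl group instead of C7′–H by the bulky base and low temperature. Ionisation of the ring aryloxy group instead of the silyloxy group would only open the dioxane reversibly and converge on the same product.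

**Compound list**

1 | pristimerin (methyl ester of celastrol, natural configuration) | O=C1C=C2C(C(C)=C1O)=CC=C1[C@@]2(C)CC[C@@]2(C)[C@@H]3C[C@](C)(C(=O)OC)CC[C@]3(C)CC[C@]12C | starting material
2 | pristimerol (6-H2 catechol) | Oc1cc2c(c(C)c1O)CC=C1[C@@]2(C)CC[C@@]2(C)[C@@H]3C[C@](C)(C(=O)OC)CC[C@]3(C)CC[C@]12C | intermediate
3 | pristimerol 2,3-diacetate | CC(=O)Oc1cc2c(c(C)c1OC(C)=O)CC=C1[C@@]2(C)CC[C@@]2(C)[C@@H]3C[C@](C)(C(=O)OC)CC[C@]3(C)CC[C@]12C | intermediate
4 | 6-oxopristimerol 2,3-diacetate | CC(=O)Oc1cc2c(c(C)c1OC(C)=O)C(=O)C=C1[C@@]2(C)CC[C@@]2(C)[C@@H]3C[C@](C)(C(=O)OC)CC[C@]3(C)CC[C@]12C | intermediate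
5 | 6-oxopristimerol | Oc1cc2c(c(C)c1O)C(=O)C=C1[C@@]2(C)CC[C@@]2(C)[C@@H]3C[C@](C)(C(=O)OC)CC[C@]3(C)CC[C@]12C | intermediate
6 | (R)-citronellal, (3R)-3,7-dimethyloct-6-enal | CC(C)=CCC[C@@H](C)CC=O | starting material
7 | (6R)-8,8-dimethoxy-2,6-dimethyloct-2-ene | CC(C)=CCC[C@@H](C)CC(OC)OC | intermediate
8 | (2E,6R)-8,8-dimethoxy-2,6-dimethyloct-2-en-1-ol | OC/C(C)=C/CC[C@@H](C)CC(OC)OC | intermediate
9 | [(1R,2R)-2-[(3R)-5,5-dimethoxy-3-methylpentyl]-1-methylcyclopropyl]methanol | OC[C@]1(C)C[C@H]1CC[C@@H](C)CC(OC)OC | intermediate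
10 | (1R,2R)-2-[(3R)-5,5-dimethoxy-3-methylpentyl]-1-methylcyclopropane-1-carbaldehyde | O=C[C@]1(C)C[C@H]1CC[C@@H](C)CC(OC)OC | intermediate
11 | hydrazone of 10 | NN=C[C@]1(C)C[C@H]1CC[C@@H](C)CC(OC)OC | intermediate
12 | (1R)-1-[(3R)-5,5-dimethoxy-3-methylpentyl]-2,2-dimethylcyclopropane | CC1(C)C[C@H]1CC[C@@H](C)CC(OC)OC | intermediate
13 | (3R)-5-[(1R)-2,2-dimethylcyclopropyl]-3-methylpentanal | CC1(C)C[C@H]1CC[C@@H](C)CC=O | intermediate
14 | 1-bromobut-2-yne | CC#CCBr | starting material
15 | N-tert-butyl imine of 13 | CC1(C)C[C@H]1CC[C@@H](C)CC=NC(C)(C)C | intermediate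
16 | N-tert-butyl imine of 17 | CC#CCC(C=NC(C)(C)C)[C@H](C)CC[C@@H]1CC1(C)C | intermediate
17 | (3R)-2-(but-2-yn-1-yl)-5-[(1R)-2,2-dimethylcyclopropyl]-3-methylpentanal (both C2 epimers) | CC#CCC(C=O)[C@H](C)CC[C@@H]1CC1(C)C | intermediate
18 | 5-[(2R)-4-[(1R)-2,2-dimethylcyclopropyl]butan-2-yl]-2-methylcyclopent-2-en-1-one (both C5 epimers) | CC1=CCC([C@H](C)CC[C@@H]2CC2(C)C)C1=O | intermediate
19 | tert-butyl-[[2-[(2R)-4-[(1R)-2,2-dimethylcyclopropyl]butan-2-yl]-5-methylcyclopenta-1,4-dien-1-yl]oxy]dimethylsilane | CC1=CCC([C@H](C)CC[C@@H]2CC2(C)C)=C1O[Si](C)(C)C(C)(C)C | intermediate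
20 | o-quinone of 5 (2,3-dioxo, ring A quinone; 6-oxo) | O=C1C=C2C(=C(C)C1=O)C(=O)C=C1[C@@]2(C)CC[C@@]2(C)[C@@H]3C[C@](C)(C(=O)OC)CC[C@]3(C)CC[C@]12C | intermediate
21 | silyl ketal: 6-oxopristimerol O3–C1′/O2–C5′ dioxane fused to the 4′-methylcyclopent-3′-ene, 5′-OTBS, 1′-[(2R)-4-[(1R)-2,2-dimethylcyclopropyl]butan-2-yl], (1′S,5′R) | CC1(C)C[C@H]1CC[C@@H](C)[C@@]23CC=C(C)[C@]2(O[Si](C)(C)C(C)(C)C)Oc1cc2c(c(C)c1O3)C(=O)C=C1[C@@]2(C)CC[C@@]2(C)[C@@H]3C[C@](C)(C(=O)OC)CC[C@]3(C)CC[C@]12C | intermediate
22 | CNP0317749.1 | C=C(C)[C@@H]1CC[C@@H](C)[C@@]23CC=C(C)[C@]2(C1)Oc1cc2c(c(C)c1O3)C(=O)C=C1[C@@]2(C)CC[C@@]2(C)[C@@H]3C[C@](C)(C(=O)OC)CC[C@]3(C)CC[C@]12C | target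

**Step count.** Total: 14 steps. Longest linear sequence: 11 steps (6 to 22, steps 4–14). The triterpene branch has 3 steps before the union at step 13.

**Steps most likely to fail**

Step 14 (Proposed new method). The cyclopropane may be too weak a σ-nucleophile for the stabilised C5′ cation, so that the cation is lost by proton elimination to a cyclopentadiene or by triflate capture. Attack may also occur through the substituted corner (six-membered ring), or the C11′ cation may lose the C7′ proton (isopropylidene isomer). The fallback uses known chemistry and keeps the seven-membered ring as the last ring; it sets out from 6 and 5 and comes back at 22. Ethenolysis of 6 (ethylene, second-generation Grubbs catalyst) gives (3R)-3-methylhept-6-enal F1. Its N-tert-butyl imine F2 is lithiated and alkylated with 14 to the alkylated imine F3, and hydrolysis gives (3R)-2-(but-2-yn-1-yl)-3-methylhept-6-enal F4. Rhodium-catalysed hydroacylation as in step 11 gives 5-[(2R)-hex-5-en-2-yl]-2-methylcyclopent-2-en-1-one F5, and LiN(i-Pr)2/TBSCl gives its cross-conjugated silyl dienol ether F6. Cycloaddition with quinone 20 (from 5, as in step 13) gives the vinyl-terminated silyl ketal F7. SnBr4 in CH2Cl2 at −78 °C then ionises the same ketal and the terminal alkene closes the seven-membered ring in a bromide-terminated Prins cyclization (C5′–C6′ bond, secondary cation at C7′ trapped by bromide), giving the 7′-bromo compound F8. Nickel-catalysed reductive cross-coupling of F8 with 2-bromopropene (NiBr2(dme), 4,4′-di-tert-butyl-2,2′-bipyridine, Zn, DMA) installs the isopropenyl group and should give 22. The C7′ configuration then rests on radical capture at nickel and is not secured, so separation of C7′ epimers must be expected.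

Step 13. The quinone may approach the wrong face of the enol ether (substrate control rests only on A(1,3) strain), electron transfer or C-alkylation may compete with cycloaddition, and 19 may isomerise by 1,5-hydrogen shift before it reacts. The fallback replaces substrate control by reagent control; it sets out from 5 and 19 and comes back at 21. Quinone 20 is chelated through its 1,2-dicarbonyl unit to Cu(OTf)2 bearing a chiral tert-butyl-bis(oxazoline) ligand (the ligand antipode that matches the C10′ bias is chosen) and is reacted with 19 at −78 °C, which also lowers the temperature at which the cycloaddition competes with isomerisation of 19. No new compound is formed.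

Step 11. The α-branched aldehyde may decarbonylate at rhodium, or the alkyne may oligomerise, instead of undergoing trans-hydroacylation. The fallback builds the cyclopentenone by ring-closing metathesis; it sets out from 13 (through its imine 15) and comes back at 18. Lithiated 15 is alkylated with allyl bromide to the allylated imine F9, and hydrolysis gives (3R)-5-[(1R)-2,2-dimethylcyclopropyl]-3-methyl-2-(prop-2-en-1-yl)pentanal F10. Addition of isopropenylmagnesium bromide gives (5R)-7-[(1R)-2,2-dimethylcyclopropyl]-2,5-dimethyl-4-(prop-2-en-1-yl)hept-1-en-3-ol F11, and Dess–Martin oxidation gives (5R)-7-[(1R)-2,2-dimethylcyclopropyl]-2,5-dimethyl-4-(prop-2-en-1-yl)hept-1-en-3-one F12. Ring-closing metathesis with the second-generation Grubbs catalyst then closes the 2-methylcyclopentenone 18.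

Further compounds
F1 | step 14 | (3R)-3-methylhept-6-enal | C=CCC[C@@H](C)CC=O
F2 | step 14 | N-tert-butyl imine of F1 | C=CCC[C@@H](C)CC=NC(C)(C)C
F3 | step 14 | N-tert-butyl imine of F4 | CC#CCC(C=NC(C)(C)C)[C@H](C)CCC=C
F4 | step 14 | (3R)-2-(but-2-yn-1-yl)-3-methylhept-6-enal | CC#CCC(C=O)[C@H](C)CCC=C
F5 | step 14 | 5-[(2R)-hex-5-en-2-yl]-2-methylcyclopent-2-en-1-one | CC1=CCC([C@H](C)CCC=C)C1=O
F6 | step 14 | tert-butyl-[[2-[(2R)-hex-5-en-2-yl]-5-methylcyclopenta-1,4-dien-1-yl]oxy]dimethylsilane | CC1=CCC([C@H](C)CCC=C)=C1O[Si](C)(C)C(C)(C)C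
F7 | step 14 | silyl ketal analogue of 21 with a (2R)-hex-5-en-2-yl chain on C1′ | C=CCC[C@@H](C)[C@@]23CC=C(C)[C@]2(O[Si](C)(C)C(C)(C)C)Oc1cc2c(c(C)c1O3)C(=O)C=C1[C@@]2(C)CC[C@@]2(C)[C@@H]3C[C@](C)(C(=O)OC)CC[C@]3(C)CC[C@]12C
F8 | step 14 | 7′-bromo analogue of 22 (bromine in place of the isopropenyl group, C7′ unassigned) | BrC1CC[C@@H](C)[C@@]23CC=C(C)[C@]2(C1)Oc1cc2c(c(C)c1O3)C(=O)C=C1[C@@]2(C)CC[C@@]2(C)[C@@H]3C[C@](C)(C(=O)OC)CC[C@]3(C)CC[C@]12C
F0 | step 13 | none | none
F9 | step 11 | N-tert-butyl imine of F10 | C=CCC(C=NC(C)(C)C)[C@H](C)CC[C@@H]1CC1(C)C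
F10 | step 11 | (3R)-5-[(1R)-2,2-dimethylcyclopropyl]-3-methyl-2-(prop-2-en-1-yl)pentanal | C=CCC(C=O)[C@H](C)CC[C@@H]1CC1(C)C
F11 | step 11 | (5R)-7-[(1R)-2,2-dimethylcyclopropyl]-2,5-dimethyl-4-(prop-2-en-1-yl)hept-1-en-3-ol | C=CCC(C(O)C(C)=C)[C@H](C)CC[C@@H]1CC1(C)C
F12 | step 11 | (5R)-7-[(1R)-2,2-dimethylcyclopropyl]-2,5-dimethyl-4-(prop-2-en-1-yl)hept-1-en-3-one | C=CCC(C(=O)C(C)=C)[C@H](C)CC[C@@H]1CC1(C)C
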